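The plan disconnects the single bond between the two CH carbons at the centre of the (2E,4E)-diene carried by C5 of the γ-lactone ring (C3–C4 of the 6-(hydroxymethyl)deca-2,4-dien-2-yl chain). Because this bond joins two alkenes whose E geometries can be fixed separately, one stereoretentive Suzuki–Miyaura coupling unites two complete, unprotected halves and gives the target in the last operation. Its precursors are an alkenyl pinacolboronate made in two steps from hexanal and a trisubstituted vinyl iodide that already holds the all-trans lactone, the second diene and the syn-ketol.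

Key step: step 14

Step 1
Reactants: 1 hexanal; 2 formaldehyde
Product: 3 (S)-2-(hydroxymethyl)hexanal
Conditions: (R)-2-[diphenyl(trimethylsilyloxy)methyl]pyrrolidine (10 mol %), 37% aq. HCHO, pH 7 phosphate buffer, toluene, rt; used crude
Reagents that add atoms: none
Why: Organocatalytic α-hydroxymethylation (enamine-mediated cross-aldol with formaldehyde) should work because the diphenyl(silyloxy)methyl group of the (R)-catalyst shields one face of the E-enamine, so that formaldehyde adds to the open face and sets the (S) centre.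

Step 2
Reactants: 3 (S)-2-(hydroxymethyl)hexanal; 4 2-(dichloromethyl)-4,4,5,5-tetramethyl-1,3,2-dioxaborolane
Product: 6 (2R,3E)-2-butyl-4-(4,4,5,5-tetramethyl-1,3,2-dioxaborolan-2-yl)but-3-en-1-ol, via geminal dichromium reagent 5 (not isolated)
Conditions: CrCl2 (8 equiv), LiI (4 equiv), THF, rt
Reagents that add atoms: none
Why: Takai–Utimoto boryl-olefination should convert the aldehyde into the E-alkenylboronate by addition of 5 and elimination, under non-basic conditions that leave the α-stereocentre (R only through the change in CIP ranking) and the free hydroxyl untouched.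

Step 3
Reactants: 7 (R)-4-benzyl-3-propanoyl-1,3-oxazolidin-2-one; 8 acrolein
Product: 10 (R)-4-benzyl-3-[(2R,3S)-3-hydroxy-2-methylpent-4-enoyl]-1,3-oxazolidin-2-one, via boron enolate 9 (not isolated)
Conditions: Bu2BOTf, Et3N, CH2Cl2, 0 °C; 8, −78 → 0 °C; then pH 7 buffer, MeOH, H2O2, 0 °C
Reagents that add atoms: none
Why: Evans syn-aldol reaction, in which Z-boron enolate 9 should add to acrolein through a chair Zimmerman–Traxler transition state on the face away from the benzyl group of the auxiliary, setting the (2R,3S) centres.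

Step 4
Reactants: 10 (R)-4-benzyl-3-[(2R,3S)-3-hydroxy-2-methylpent-4-enoyl]-1,3-oxazolidin-2-one
Product: 11 (2R,3S)-3-hydroxy-N-methoxy-N,2-dimethylpent-4-enamide
Conditions: MeNH(OMe)·HCl, AlMe3, THF, −20 → 0 °C
Reagents that add atoms: N,O-dimethylhydroxylamine hydrochloride, CNOC.Cl
Why: Weinreb transamidation with the aluminium amide, assisted by the β-alkoxide, should cleave only the exocyclic imide carbonyl and leave both stereocentres intact.

Step 5
Reactants: 11 (2R,3S)-3-hydroxy-N-methoxy-N,2-dimethylpent-4-enamide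
Product: 12 (3R,4S)-4-hydroxy-3-methylhex-5-en-2-one
Conditions: MeMgBr (3 equiv), THF, −20 → 0 °C; aq. NH4Cl
Reagents that add atoms: methylmagnesium bromide, C[Mg]Br
Why: Weinreb ketone synthesis, in which the N-methoxy-N-methylamide should take up one methyl group only and release the methyl ketone on work-up, the low temperature guarding the epimerizable α-centre.

Step 6
Reactants: 13 prop-2-yn-1-ol
Product: 15 (E)-3-iodo-2-methylprop-2-en-1-ol, via alkenylalane 14 (not isolated)
Conditions: AlMe3 (3 equiv), Cp2ZrCl2 (0.25 equiv), CH2Cl2, 0 °C → rt; then I2, THF, −30 → 0 °C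
Reagents that add atoms: trimethylaluminium, C[Al](C)C; iodine, II
Why: Negishi zirconium-catalysed carboalumination should add methyl and aluminium syn across the alkyne with methyl on the internal carbon, and iodinolysis of the C–Al bond of 14 with retention then gives the E-iodide.

Step 7
Reactants: 15 (E)-3-iodo-2-methylprop-2-en-1-ol
Product: 16 (E)-3-iodo-2-methylprop-2-enal
Conditions: MnO2, CH2Cl2, rt; used as a solution
Reagents that add atoms: none
Why: Allylic alcohol oxidation with MnO2 should give the enal without touching the vinyl iodide or the alkene geometry.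

Step 8
Reactants: 16 (E)-3-iodo-2-methylprop-2-enal; 17 (E)-but-2-ene
Product: 20 (1E,3S,4S)-1-iodo-2,4-dimethylhexa-1,5-dien-3-ol, via crotylpotassium 18 (not isolated), via crotylborane 19 (not isolated)
Conditions: 17, KOtBu, n-BuLi, THF, −78 → −45 °C; (−)-Ipc2BOMe, −78 °C; BF3·OEt2; 16, −78 °C; then NaOH, H2O2
Reagents that add atoms: none
Why: Brown crotylboration, in which E-crotylborane 19 should add through a chair transition state to give the anti relationship while the isopinocampheyl groups derived from (+)-α-pinene select the aldehyde face that leads to the (3S,4S) alcohol.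

Step 9
Reactants: 20 (1E,3S,4S)-1-iodo-2,4-dimethylhexa-1,5-dien-3-ol
Product: 22 (3S,4S,5E)-6-iodo-3,5-dimethylhex-5-ene-1,4-diol, via bis-borane adduct 21 (not isolated)
Conditions: 9-BBN (2.5 equiv), THF, 0 °C → rt; then NaOH, H2O2, 0 °C
Reagents that add atoms: hydrogen peroxide, OO
Why: Hydroboration–oxidation, in which 9-BBN should add anti-Markovnikov to the monosubstituted alkene only, the trisubstituted iodoalkene being too hindered and electron-poor, before oxidation of the C–B bond gives the primary alcohol.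

Step 10
Reactants: 22 (3S,4S,5E)-6-iodo-3,5-dimethylhex-5-ene-1,4-diol
Product: 24 (4S,5S)-5-[(E)-1-iodoprop-1-en-2-yl]-4-methyloxolan-2-one, via lactol 23 (not isolated)
Conditions: TEMPO (0.2 equiv), PhI(OAc)2 (2.5 equiv), CH2Cl2, rt
Reagents that add atoms: none
Why: TEMPO/PhI(OAc)2 oxidative lactonization should oxidize the primary alcohol selectively, the aldehyde closing with the C4 hydroxyl to lactol 23, which is oxidized on to the γ-lactone with both stereocentres unchanged.

Step 11
Reactants: 24 (4S,5S)-5-[(E)-1-iodoprop-1-en-2-yl]-4-methyloxolan-2-one; 25 (E)-3-ethoxy-2-methylprop-2-enal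
Product: 28 (E)-3-[(3S,4S,5S)-5-[(E)-1-iodoprop-1-en-2-yl]-4-methyl-2-oxooxolan-3-yl]-2-methylprop-2-enal, via lithium enolate 26 (not isolated), via aldol adduct 27 (not isolated)
Conditions: LiN(SiMe3)2, THF, −78 °C; 25, −78 °C; then 1 M HCl, THF, 0 °C → rt
Reagents that add atoms: water, O
Why: Aldol addition followed by acid-induced transposition of the resulting vinylogous hemiacetal (Stork–Danheiser-type sequence), in which enolate 26 should react on the face anti to the C4 methyl group, setting C3 trans, and ionization of the carbinol next to the enol ether of 27 gives the E-enal without elimination toward C3.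

Step 12
Reactants: 28 (E)-3-[(3S,4S,5S)-5-[(E)-1-iodoprop-1-en-2-yl]-4-methyl-2-oxooxolan-3-yl]-2-methylprop-2-enal
Product: 29 (3S,4S,5S)-5-[(E)-1-iodoprop-1-en-2-yl]-4-methyl-3-[(1E)-2-methylbuta-1,3-dien-1-yl]oxolan-2-one
Conditions: Zn, CH2Br2, TiCl4, THF/CH2Cl2, 0 °C → rt
Reagents that add atoms: dibromomethane, BrCBr
Why: Lombardo-type titanium–zinc methylenation is non-basic and aldehyde-selective, so the acidic C3–H, the lactone and the vinyl iodide should survive.

Step 13
Reactants: 29 (3S,4S,5S)-5-[(E)-1-iodoprop-1-en-2-yl]-4-methyl-3-[(1E)-2-methylbuta-1,3-dien-1-yl]oxolan-2-one; 12 (3R,4S)-4-hydroxy-3-methylhex-5-en-2-one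
Product: 30 (3S,4S,5S)-3-[(1E,3E,5S,6R)-5-hydroxy-2,6-dimethyl-7-oxoocta-1,3-dien-1-yl]-5-[(E)-1-iodoprop-1-en-2-yl]-4-methyloxolan-2-one
Conditions: second-generation Hoveyda–Grubbs catalyst (10 mol %), 12 (3 equiv), CH2Cl2, 40 °C
Reagents that add atoms: none
Why: Ene–diene olefin cross-metathesis should engage only the two monosubstituted alkenes, the trisubstituted alkenes being too hindered, and give the new disubstituted alkene as the E isomer while the stereocentres of 12 and 29 are not involved.

Step 14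
Reactants: 30 (3S,4S,5S)-3-[(1E,3E,5S,6R)-5-hydroxy-2,6-dimethyl-7-oxoocta-1,3-dien-1-yl]-5-[(E)-1-iodoprop-1-en-2-yl]-4-methyloxolan-2-one; 6 (2R,3E)-2-butyl-4-(4,4,5,5-tetramethyl-1,3,2-dioxaborolan-2-yl)but-3-en-1-ol
Product: 31 (3S,4S,5S)-5-[(2E,4E,6R)-6-(hydroxymethyl)deca-2,4-dien-2-yl]-3-[(1E,3E,5S,6R)-5-hydroxy-2,6-dimethyl-7-oxoocta-1,3-dien-1-yl]-4-methyloxolan-2-one
Conditions: Pd(PPh3)4 (10 mol %), TlOEt (1.8 equiv), degassed THF/H2O (3:1), rt
Reagents that add atoms: none
Why: Zerovalent palladium should insert into the C–I bond of 30 with retention, the alkenyl group of 6 is transferred to palladium after activation by ethoxide/hydroxide, and reductive elimination forms the bond between the two CH carbons of the diene. The closest known reaction type is the thallium-accelerated Suzuki–Miyaura alkenyl–alkenyl coupling used for late polyene unions. The step closes no ring and creates no stereocentre; both alkene geometries are carried over because each elementary step at the alkenyl carbons is stereoretentive. It needs chemoselectivity for the one C–I bond beside a free primary alcohol, a β-hydroxy ketone and an enolizable α-alkenyl lactone. This should be secured by the speed of the TlOEt-promoted coupling at room temperature, which leaves little time for retro-aldol, elimination or enolization, and by the all-trans lactone being the thermodynamic isomer.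

Compound list
1 | hexanal | CCCCCC=O | starting material
2 | formaldehyde | C=O | starting material
3 | (S)-2-(hydroxymethyl)hexanal | CCCC[C@@H](CO)C=O | intermediate
4 | 2-(dichloromethyl)-4,4,5,5-tetramethyl-1,3,2-dioxaborolane | ClC(Cl)B1OC(C)(C)C(C)(C)O1 | starting material
5 | bis(dichlorochromio)(4,4,5,5-tetramethyl-1,3,2-dioxaborolan-2-yl)methane (geminal dichromium reagent) | Cl[Cr](Cl)C([Cr](Cl)Cl)B1OC(C)(C)C(C)(C)O1 | intermediate
6 | (2R,3E)-2-butyl-4-(4,4,5,5-tetramethyl-1,3,2-dioxaborolan-2-yl)but-3-en-1-ol | CCCC[C@H](/C=C/B1OC(C)(C)C(C)(C)O1)CO | intermediate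
7 | (R)-4-benzyl-3-propanoyl-1,3-oxazolidin-2-one | CCC(=O)N1C(=O)OC[C@H]1Cc1ccccc1 | starting material
8 | acrolein | C=CC=O | starting material
9 | (Z)-O-dibutylboryl enolate of 7 | C/C=C(\OB(CCCC)CCCC)N1C(=O)OC[C@H]1Cc1ccccc1 | intermediate
10 | (R)-4-benzyl-3-[(2R,3S)-3-hydroxy-2-methylpent-4-enoyl]-1,3-oxazolidin-2-one | C=C[C@H](O)[C@@H](C)C(=O)N1C(=O)OC[C@H]1Cc1ccccc1 | intermediate
11 | (2R,3S)-3-hydroxy-N-methoxy-N,2-dimethylpent-4-enamide | C=C[C@H](O)[C@@H](C)C(=O)N(C)OC | intermediate
12 | (3R,4S)-4-hydroxy-3-methylhex-5-en-2-one | C=C[C@H](O)[C@@H](C)C(C)=O | intermediate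
13 | prop-2-yn-1-ol | C#CCO | starting material
14 | (E)-[3-(dimethylalumanyloxy)-2-methylprop-1-enyl]dimethylalane | C[Al](C)OC/C(C)=C/[Al](C)C | intermediate
15 | (E)-3-iodo-2-methylprop-2-en-1-ol | OC/C(C)=C/I | intermediate
16 | (E)-3-iodo-2-methylprop-2-enal | O=C/C(C)=C/I | intermediate
17 | (E)-but-2-ene | C/C=C/C | starting material
18 | (E)-but-2-enylpotassium | C/C=C/C[K] | intermediate
19 | (E)-but-2-enyl-bis(isopinocampheyl)borane, isopinocampheyl groups from (+)-α-pinene | C/C=C/CB([C@@H]1C[C@@H]2C[C@H]([C@H]1C)C2(C)C)[C@@H]1C[C@@H]2C[C@H]([C@H]1C)C2(C)C | intermediate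
20 | (1E,3S,4S)-1-iodo-2,4-dimethylhexa-1,5-dien-3-ol | I/C=C(\C)[C@@H](O)[C@@H](C)C=C | intermediate
21 | O-borinate B-alkyl bis(9-borabicyclo[3.3.1]nonane) adduct of 20 | I/C=C(\C)[C@@H](OB1C2CCCC1CCC2)[C@@H](C)CCB1C2CCCC1CCC2 | intermediate
22 | (3S,4S,5E)-6-iodo-3,5-dimethylhex-5-ene-1,4-diol | I/C=C(\C)[C@@H](O)[C@@H](C)CCO | intermediate
23 | (4S,5S)-5-[(E)-1-iodoprop-1-en-2-yl]-4-methyloxolan-2-ol (lactol, both anomers) | I/C=C(\C)[C@H]1OC(O)C[C@@H]1C | intermediate
24 | (4S,5S)-5-[(E)-1-iodoprop-1-en-2-yl]-4-methyloxolan-2-one | I/C=C(\C)[C@H]1OC(=O)C[C@@H]1C | intermediate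
25 | (E)-3-ethoxy-2-methylprop-2-enal | CCO/C=C(\C)C=O | starting material
26 | lithium enolate of 24 | I/C=C(\C)[C@H]1OC(O[Li])=C[C@@H]1C | intermediate
27 | (3R,4S,5S)-3-[(E)-3-ethoxy-1-hydroxy-2-methylprop-2-enyl]-5-[(E)-1-iodoprop-1-en-2-yl]-4-methyloxolan-2-one (both carbinol epimers) | I/C=C(\C)[C@H]1OC(=O)[C@@H](C(O)/C(C)=C/OCC)[C@@H]1C | intermediate
28 | (E)-3-[(3S,4S,5S)-5-[(E)-1-iodoprop-1-en-2-yl]-4-methyl-2-oxooxolan-3-yl]-2-methylprop-2-enal | I/C=C(\C)[C@H]1OC(=O)[C@@H](/C=C(C)/C=O)[C@@H]1C | intermediate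
29 | (3S,4S,5S)-5-[(E)-1-iodoprop-1-en-2-yl]-4-methyl-3-[(1E)-2-methylbuta-1,3-dien-1-yl]oxolan-2-one | I/C=C(\C)[C@H]1OC(=O)[C@@H](/C=C(C)/C=C)[C@@H]1C | intermediate
30 | (3S,4S,5S)-3-[(1E,3E,5S,6R)-5-hydroxy-2,6-dimethyl-7-oxoocta-1,3-dien-1-yl]-5-[(E)-1-iodoprop-1-en-2-yl]-4-methyloxolan-2-one | I/C=C(\C)[C@H]1OC(=O)[C@@H](/C=C(C)/C=C/[C@H](O)[C@@H](C)C(C)=O)[C@@H]1C | intermediate
31 | (3S,4S,5S)-5-[(2E,4E,6R)-6-(hydroxymethyl)deca-2,4-dien-2-yl]-3-[(1E,3E,5S,6R)-5-hydroxy-2,6-dimethyl-7-oxoocta-1,3-dien-1-yl]-4-methyloxolan-2-one | CCCC[C@H](/C=C/C=C(\C)[C@H]1OC(=O)[C@@H](/C=C(C)/C=C/[C@H](O)[C@@H](C)C(C)=O)[C@@H]1C)CO | target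

Total step count: 14. Longest linear sequence: 9 steps (steps 6 to 14, from prop-2-yn-1-ol).

Steps most likely to fail

Step 13. The ruthenium carbene may be held as an unreactive vinylcarbene on the conjugated diene, 29 may undergo self-metathesis, or ruthenium hydrides may isomerize the allylic alcohol of 12. The fallback builds the ketol by an aldol reaction instead of joining a finished ketol. It sets out from 28: Wittig homologation with Ph3P=CHCHO (toluene, 80 °C) should give (2E,4E)-5-[(3S,4S,5S)-5-[(E)-1-iodoprop-1-en-2-yl]-4-methyl-2-oxooxolan-3-yl]-4-methylpenta-2,4-dienal F1. A syn-selective Mukaiyama aldol reaction of F1 with (Z)-2-(trimethylsilyloxy)but-2-ene follows, catalysed by the acyloxyborane made from (2R,3R)-2-O-(2,6-diisopropoxybenzoyl)tartaric acid and BH3·THF (EtCN, −78 °C). That catalyst series is chosen on the expectation that it directs attack to the Re face of the aldehyde. The product should be the trimethylsilyl ether of 30, F2, and dilute HCl returns the sequence to 30.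

Step 14. Base-induced retro-aldol cleavage or β-elimination of the ketol, or protodeboronation of the alkenylboronate, may outrun transmetalation. The fallback is a neutral Stille coupling. It sets out from 3: chromium-mediated stannyl-olefination (Bu3SnCHBr2, CrCl2, LiI, THF) should give (2R,3E)-2-butyl-4-(tributylstannyl)but-3-en-1-ol F3. F3 is coupled with 30 using Pd2(dba)3 and AsPh3 in NMP at rt, and the sequence returns at 31.

Step 2. Retro-aldol loss of formaldehyde or dehydration of the free β-hydroxy aldehyde at the Lewis-acidic chromium centre may erode yield and enantiomeric purity. The fallback masks the hydroxyl and makes the alkenylboronate by alkyne hydroboration. It sets out from 3: silylation (TBSCl, imidazole, CH2Cl2) should give (S)-2-[(tert-butyldimethylsilyloxy)methyl]hexanal F4. Ohira–Bestmann homologation (dimethyl (1-diazo-2-oxopropyl)phosphonate, K2CO3, MeOH) gives (R)-tert-butyl[(2-ethynylhexyl)oxy]dimethylsilane F5. Hydroboration with pinacolborane catalysed by Cp2Zr(H)Cl gives (R,E)-tert-butyl{[2-butyl-4-(4,4,5,5-tetramethyl-1,3,2-dioxaborolan-2-yl)but-3-enyl]oxy}dimethylsilane F6. HF·pyridine in THF removes the silyl group and returns the sequence to 6.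

Further compounds
F1 | step 13 | (2E,4E)-5-[(3S,4S,5S)-5-[(E)-1-iodoprop-1-en-2-yl]-4-methyl-2-oxooxolan-3-yl]-4-methylpenta-2,4-dienal | I/C=C(\C)[C@H]1OC(=O)[C@@H](/C=C(C)/C=C/C=O)[C@@H]1C
F2 | step 13 | trimethylsilyl ether of 30 | I/C=C(\C)[C@H]1OC(=O)[C@@H](/C=C(C)/C=C/[C@H](O[Si](C)(C)C)[C@@H](C)C(C)=O)[C@@H]1C
F3 | step 14 | (2R,3E)-2-butyl-4-(tributylstannyl)but-3-en-1-ol | CCCC[C@H](/C=C/[Sn](CCCC)(CCCC)CCCC)CO
F4 | step 2 | (S)-2-[(tert-butyldimethylsilyloxy)methyl]hexanal | CCCC[C@@H](CO[Si](C)(C)C(C)(C)C)C=O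
F5 | step 2 | (R)-tert-butyl[(2-ethynylhexyl)oxy]dimethylsilane | CCCC[C@@H](CO[Si](C)(C)C(C)(C)C)C#C
F6 | step 2 | (R,E)-tert-butyl{[2-butyl-4-(4,4,5,5-tetramethyl-1,3,2-dioxaborolan-2-yl)but-3-enyl]oxy}dimethylsilane | CCCC[C@H](/C=C/B1OC(C)(C)C(C)(C)O1)CO[Si](C)(C)C(C)(C)C
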